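A small charge of free catalyst, 0.20 mM, works the oak flask, which is the flask asked about, but each target it makes costs one partner, and partner comes from 0.0210 M of solid reagent set against 0.020 M of starting material.

| flask | starting material | second substrate | solid reagent | free catalyst | temperature | remark | time |
|---|---|---|---|---|---|---|---|
| oak | 0.020 M | 10 mM | 0.021 M | 0.20 mM | 0 °C | the very flask that is asked about, followed so far |  |
| birch | 0.020 M | 20 mM | 0.021 M | 0.20 mM | 6 °C | run made earlier |  |
| flask | 0.020 M | 10.0 mM | 0.0210 M | 0.20 mM | 0 °C |  | 4.0 h |

| run | time / min | target / % | starting material / % |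
|---|---|---|---|
| oak | 12.0 | 35 | 60 |
| oak | 40.0 | 84 | 8 |
| oak | 60.0 | 83 | 6 |
| oak | 120 | 83 | 8 |
| oak | 150 | 82 | 7 |
| oak | 180 | 84 | 5 |
| birch | 0.833 | 3 | 99 |
| birch | 1.50 | 2 | 93 |
| birch | 2.50 | 5 | 95 |
| birch | 3.00 | 9 | 91 |
| birch | 4.00 | 9 | 88 |
| birch | 5.00 | 14 | 82 |

(standard deviation of a reading: 1.5 percentage points)

- as a solid, counted per litre of solution: solid reagent
- target that was removed still counts
- the earlier runs were read with a standard deviation of 1.5 percentage points
- candidate steps: partner + catalyst intermediate A -> free catalyst + target; second substrate + free catalyst <-> catalyst intermediate B; starting material + partner -> uncatalysed product; 2 second substrate -> self-condensation product; solid reagent <-> partner; partner + catalyst intermediate B -> free catalyst + second product; starting material + free catalyst <-> catalyst intermediate A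
- at the start none of the solid reagent is in solution
- additions bring no volume worth counting

- Thursday's: at 4.0 h add free catalyst, 100 % of the amount charged, then wait 4.0 h
- Friday's: at 4.0 h take out 90 % of the target then present, then wait 4.0 h
- Wednesday's: change nothing and wait 4.0 h more
- Saturday's: at 4.0 h raise the temperature by 25 K, then wait 4.0 h

* target, in percent of the starting material first charged, at 4.0 h
* which option adds most target ("none" when 2 percentage points or less is all one gets) (Thursday's / Friday's / Wednesday's / Saturday's / none)
* target present, with what was taken out counted in, in percent of the starting material first charged, after Thursday's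
* target present, with what was taken out counted in, in percent of the starting material first charged, after Friday's

**Where did oak stop?** From 40.0 min to 180 min, target reads about 83.2 % and starting material about 6.80 %.

**Stopped, or slowed?** Stopped, as far as readings with a scatter of 1.5 percentage points can tell: target reads 84 % at 40.0 min and 84 % at 180 min.

**Then count the partner.** Starting material consumed took one partner each, whether it became target or uncatalysed product, and that comes to 18.6 mM. The rest of the solid charge, 2.36 mM, is the side draw: partner taken through catalyst intermediate B into second product. Up to 0.20 mM of starting material may sit on the catalyst, so the draw is uncertain by that much. Second substrate, charged at 10.0 mM, is more than that draw.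

**Isn't that circular? You assumed the partner was spent.** The arithmetic is circular, so the evidence must lie elsewhere. The candidate steps hold no catalyst death, and starting material also reacts with partner without catalyst, yet its readings stay flat for 140 min. I therefore take partner as the limiting reagent: 0.0210 M less the draw leaves 18.6 mM, short of 0.020 M by 1.40 mM.

**And the options?** None of them adds solid reagent, and target, uncatalysed product and second product each cost one partner. I commit to about 83.2 % at 4.0 h, with no useful option.

The forecast gives 83.2 %, best option none, 83.3 % after Thursday's and 83.3 % after Friday's: “So the partner is exhausted.”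

The flask gives 83.7 %, best option none, 83.7 % after Thursday's and 83.7 % after Friday's.

    partner + catalyst intermediate A → free catalyst + target (k = 140 L mol⁻¹ s⁻¹, Ea = 35.0 kJ mol⁻¹)
    second substrate + free catalyst ⇌ catalyst intermediate B (K = 2000 L mol⁻¹, k = 7.00 L mol⁻¹ s⁻¹, Ea = 45.0 kJ mol⁻¹, ΔH = −47.0 kJ mol⁻¹)
    starting material + partner → uncatalysed product (k = 0.0850 L mol⁻¹ s⁻¹, Ea = 58.0 kJ mol⁻¹)
    2 second substrate → self-condensation product (k = 0.140 L mol⁻¹ s⁻¹, Ea = 61.0 kJ mol⁻¹)
    solid reagent ⇌ partner, rate k5*(cs5 - [partner]) while solid is left; crystals form when [partner] > cs5 (solubility = 20.0 mM, k = 7.50 × 10⁻⁴ s⁻¹)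
    partner + catalyst intermediate B → free catalyst + second product (k = 39.0 L mol⁻¹ s⁻¹, Ea = 37.0 kJ mol⁻¹)
    starting material + free catalyst ⇌ catalyst intermediate A (K = 4700 L mol⁻¹, k = 11.0 L mol⁻¹ s⁻¹, Ea = 44.0 kJ mol⁻¹, ΔH = −63.0 kJ mol⁻¹)
    (constants at 0 °C)

In the flask, the dissolving of solid reagent had 100 % of its turnover behind it at 48.0 min, and target formation had 86 % of its own at 24.0 min. At 120 min solid reagent stands at 0 % and partner at 0 M, while target stays at 83.7 % through 240 min. Second product at 240 min is 0.00263 M, against the draw of 2.36 mM reckoned from the oak readings.

In the neighbour flask with 0.012 M of starting material, oak's draw leaves 18.6 mM of partner, more than that flask's starting material needs, so starting material should end first, with about 6.64 mM of partner over. The computed neighbour has starting material 0 %, partner 0.00527 M, second product 0.00373 M and target 88.7 %: the order holds, but the draw there is larger than oak's 2.36 mM.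

(All runs come from a simulation with constants of no real substance; noise was put on by code.)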